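**Plan**

- Retrosynthesis (azulene numbering): cut the anisoate C–O bond; take the C7 carbinol and the C5=C6 double bond back through a 7-ketone to a C7=C8 alkene; cut the C3–isopropyl bond back to a C3 ketone; then cut C3a–C8a and C5–C6 together, which opens both rings to an acyclic diazo trienone.
- Enabling feature: in the seven-membered ring, C3a–C4–C5 is a three-carbon unit with oxygen on its middle carbon (a 2-siloxyvinyl carbene centred on C3a) and C6–C7–C8–C8a is a 1,3-diene. The C3 carbinol carbon next to C3a serves as the ketone that stabilises the carbenoid and, with C2 and C1, as the tether that becomes the five-membered ring.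
- Forward order: crotonaldehyde to a dienyl bromide, alkylation of the acetylacetone dianion, diazo transfer and enol silylation give the chain. One Rh-catalysed operation closes the five-membered ring (cyclopropanation) and then the seven-membered ring (divinylcyclopropane Cope). Isopropyl addition, ring-fusion equilibration, directed reduction, anisoylation and adjustment at C5–C7 follow.
- Stereochemistry: C8a from the chiral Rh carboxylate; C3 from Grignard attack anti to the angular methyl; C3a from chelation-controlled equilibration; C4 from hydroxyl-directed hydride delivery; C7 from hydride attack anti to the angular methyl.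

Key step: step 7

Remark: ring positions follow azulene numbering (C1–C3, C3a, C4–C8, C8a); Rh2(PTAD)4 (PTAD = (1-adamantyl)(N-phthalimido)acetate) is defined as the catalyst enantiomer that gives the (8aR) series.

**Route**

Step 1
Reactants: 1 (E)-but-2-enal; 2 ethyl 2-(triphenylphosphoranylidene)propanoate
Product: 3 ethyl (2E,4E)-2-methylhexa-2,4-dienoate
Conditions: CH2Cl2, rt
Reagents that add atoms: none
Why: The stabilised ylide reacts with the aldehyde in a Wittig olefination under thermodynamic control, so the new trisubstituted double bond should be (E) while the (E)-crotyl double bond is carried through unchanged.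

Step 2
Reactants: 3 ethyl (2E,4E)-2-methylhexa-2,4-dienoate
Product: 4 (2E,4E)-2-methylhexa-2,4-dien-1-ol
Conditions: i-Bu2AlH (2.2 equiv), CH2Cl2, −78 °C to 0 °C; aqueous KNaC4H4O6 work-up
Reagents that add atoms: none
Why: i-Bu2AlH reduces the conjugated ester to the primary allylic alcohol by 1,2-hydride delivery (ester reduction) without touching the diene.

Step 3
Reactants: 4 (2E,4E)-2-methylhexa-2,4-dien-1-ol
Product: 5 (2E,4E)-1-bromo-2-methylhexa-2,4-diene
Conditions: PBr3 (0.4 equiv), Et2O, −10 °C; used crude
Reagents that add atoms: phosphorus tribromide, BrP(Br)Br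
Why: PBr3 converts the primary dienylic alcohol into the bromide by SN2 displacement of the phosphite ester, and the conjugated primary bromide is also the thermodynamically preferred allylic isomer.

Step 4
Reactants: 5 (2E,4E)-1-bromo-2-methylhexa-2,4-diene; 6 pentane-2,4-dione
Product: 7 (7E,9E)-7-methylundeca-7,9-diene-2,4-dione
Conditions: 6, NaH then n-BuLi, THF, 0 °C; then 5, 0 °C to rt; dilute HCl work-up
Reagents that add atoms: none
Why: In this Huckin–Weiler dianion alkylation the terminal carbanion of the acetylacetone dianion is the most nucleophilic site and displaces the primary allylic bromide by SN2, so the chain is extended at the methyl group only.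

Step 5
Reactants: 7 (7E,9E)-7-methylundeca-7,9-diene-2,4-dione
Product: 8 (7E,9E)-3-diazo-7-methylundeca-7,9-diene-2,4-dione
Conditions: 4-acetamidobenzenesulfonyl azide, Et3N, MeCN, 0 °C to rt
Reagents that add atoms: 4-acetamidobenzenesulfonyl azide, CC(=O)Nc1ccc(cc1)S(=O)(=O)N=[N+]=[N-]
Why: Regitz diazo transfer occurs at the doubly activated C3 methylene of the 1,3-diketone, the only position acidic enough for Et3N.

Step 6
Reactants: 8 (7E,9E)-3-diazo-7-methylundeca-7,9-diene-2,4-dione
Product: 9 (7E,9E)-2-[(tert-butyldimethylsilyl)oxy]-3-diazo-7-methylundeca-1,7,9-trien-4-one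
Conditions: LiN(i-Pr)2 (1.1 equiv), THF, −78 °C; then TBSOTf (1.2 equiv), −78 °C
Reagents that add atoms: tert-butyldimethylsilyl trifluoromethanesulfonate, CC(C)(C)[Si](C)(C)OS(=O)(=O)C(F)(F)F
Why: Kinetic deprotonation by the hindered amide base should take place at the unhindered acetyl methyl group in preference to the C5 methylene, and O-silylation of this enolate gives the 2-siloxyvinyl diazoketone (enoldiazoketone formation) with the diazo group intact.

Step 7
Reactants: 9 (7E,9E)-2-[(tert-butyldimethylsilyl)oxy]-3-diazo-7-methylundeca-1,7,9-trien-4-one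
Product: 11 (6R,8aR)-4-[(tert-butyldimethylsilyl)oxy]-6,8a-dimethyl-2,5,6,8a-tetrahydroazulen-3(1H)-one, via cis-divinylcyclopropane 10 (not isolated)
Conditions: Rh2(PTAD)4 (1 mol %, whichever enantiomer delivers the (8aR) product), hexane/CH2Cl2, −20 °C to rt, slow addition of 9; then toluene, 80 °C
Reagents that add atoms: none
Why: Loss of N2 at the Rh carboxylate gives a 2-siloxyvinyl carbenoid centred on the future C3a, which adds to the proximal (E)-trisubstituted alkene in a concerted, asynchronous cyclopropanation; this closes the five-membered ring as a bicyclo[3.1.0]hexan-2-one (ring closure by intramolecular [2+1] addition across the alkene four atoms away) and makes the C3a–C8a bond at the quaternary carbon. Because the tether holds C3 and C1 on one face of the cyclopropane and the alkene is (E), the siloxyvinyl and propenyl groups of 10 are necessarily cis, so 10 undergoes a Cope rearrangement through the boat transition state, which makes the C5–C6 bond and expands the three-membered ring to the seven-membered ring (closure by [3,3]-sigmatropic ring expansion, overall a formal 4+3 annulation). The closest known reaction type is the Davies tandem cyclopropanation/Cope rearrangement of vinyldiazo carbonyl compounds with dienes in its intramolecular form, here with a siloxyvinyl (enoldiazo) ketone. C8a, the only new stereocentre that survives to the target, is set by the alkene face that the chiral carboxylate ligands of Rh2(PTAD)4 expose to the carbenoid, whereas C6 follows from the boat geometry (the (E)-methyl ends trans to the angular methyl) and is erased in step 14. The step needs chemoselectivity for the proximal alkene, which the five-membered-ring transition state and the inertness of trans-disubstituted alkenes toward donor/acceptor carbenoids should secure, and it needs the Cope rearrangement to outrun the homo-1,5-hydrogen shift of the syn methyl group, which the 2-siloxy substituent and only gentle heating should secure.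

Step 8
Reactants: 11 (6R,8aR)-4-[(tert-butyldimethylsilyl)oxy]-6,8a-dimethyl-2,5,6,8a-tetrahydroazulen-3(1H)-one
Product: 13 (3R,6R,8aR)-3-hydroxy-6,8a-dimethyl-3-(propan-2-yl)-2,3,3a,5,6,8a-hexahydroazulen-4(1H)-one as its C3a epimers, via silyl enol ether carbinol 12 (not isolated)
Conditions: i-PrMgCl (1.5 equiv), LaCl3·2LiCl (1.0 equiv), THF, −20 °C; then AcOH, n-Bu4NF, 0 °C
Reagents that add atoms: isopropylmagnesium chloride, CC(C)[Mg]Cl
Why: The lanthanide-activated Grignard reagent adds 1,2 to the vinylogous-ester carbonyl (the first stage of a Stork–Danheiser sequence) from the face opposite the angular methyl group, which sets C3, and buffered fluoride then cleaves the enol silane without the acid that would ionise the tertiary allylic alcohol, so the ketol should result as a mixture at the ring-fusion carbon C3a.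

Step 9
Reactants: 13 (3R,6R,8aR)-3-hydroxy-6,8a-dimethyl-3-(propan-2-yl)-2,3,3a,5,6,8a-hexahydroazulen-4(1H)-one as its C3a epimers
Product: 14 (3R,3aR,6R,8aR)-3-hydroxy-6,8a-dimethyl-3-(propan-2-yl)-2,3,3a,5,6,8a-hexahydroazulen-4(1H)-one (trans-fused)
Conditions: MgBr2·OEt2 (2 equiv), Et3N (3 equiv), CH2Cl2, rt; pH 7 buffer
Reagents that add atoms: none
Why: Soft enolisation with MgBr2 and Et3N makes C3a reversible, and only the trans-fused epimer, whose C3 alkoxide and C4 carbonyl are cis on the five-membered ring, can close the six-membered magnesium chelate and at the same time keep the acyl carbon trans to the isopropyl group, so this epimer should be the thermodynamic sink.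

Step 10
Reactants: 14 (3R,3aR,6R,8aR)-3-hydroxy-6,8a-dimethyl-3-(propan-2-yl)-2,3,3a,5,6,8a-hexahydroazulen-4(1H)-one
Product: 15 (3R,3aS,4S,6R,8aR)-6,8a-dimethyl-3-(propan-2-yl)-1,2,3,3a,4,5,6,8a-octahydroazulene-3,4-diol
Conditions: Me4NBH(OAc)3 (5 equiv), MeCN/AcOH (1:1), −30 °C to 0 °C
Reagents that add atoms: none
Why: In this Evans–Saksena reduction the triacetoxyborohydride exchanges one acetate for the tertiary C3 hydroxyl and delivers hydride intramolecularly to the C4 carbonyl from the face of the C3–O bond, which should give the 1,3-anti diol with the (4S) carbinol.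

Step 11
Reactants: 15 (3R,3aS,4S,6R,8aR)-6,8a-dimethyl-3-(propan-2-yl)-1,2,3,3a,4,5,6,8a-octahydroazulene-3,4-diol; 16 4-methoxybenzoyl chloride
Product: 17 (3R,3aS,4S,6R,8aR)-3-hydroxy-6,8a-dimethyl-3-(propan-2-yl)-1,2,3,3a,4,5,6,8a-octahydroazulen-4-yl 4-methoxybenzoate
Conditions: DMAP, Et3N, CH2Cl2, 0 °C to 40 °C
Reagents that add atoms: none
Why: DMAP-catalysed acylation (acyl chloride esterification) takes place at the secondary C4 hydroxyl only, because the tertiary C3 hydroxyl is too hindered to react.

Step 12
Reactants: 17 (3R,3aS,4S,6R,8aR)-3-hydroxy-6,8a-dimethyl-3-(propan-2-yl)-1,2,3,3a,4,5,6,8a-octahydroazulen-4-yl 4-methoxybenzoate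
Product: 18 (3R,3aS,4S,6R,8aR)-3,7-dihydroxy-6,8a-dimethyl-3-(propan-2-yl)decahydroazulen-4-yl 4-methoxybenzoate as its C7 epimers
Conditions: BH3·THF (3 equiv), THF, 0 °C to rt; then NaBO3·4H2O, H2O, rt
Reagents that add atoms: sodium perborate tetrahydrate, [Na+].[O-]OB=O.O.O.O.O
Why: In this Brown hydroboration–oxidation boron should add to C7, the alkene carbon remote from the quaternary C8a, and the configuration of the new carbinol is irrelevant because it is oxidised in the next step.

Step 13
Reactants: 18 (3R,3aS,4S,6R,8aR)-3,7-dihydroxy-6,8a-dimethyl-3-(propan-2-yl)decahydroazulen-4-yl 4-methoxybenzoate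
Product: 19 (3R,3aS,4S,6R,8aR)-3-hydroxy-6,8a-dimethyl-7-oxo-3-(propan-2-yl)decahydroazulen-4-yl 4-methoxybenzoate
Conditions: Dess–Martin periodinane, NaHCO3, CH2Cl2, rt
Reagents that add atoms: none
Why: Dess–Martin oxidation converts the secondary C7 alcohol into the ketone under buffered conditions that leave the tertiary alcohol and the ester untouched.

Step 14
Reactants: 19 (3R,3aS,4S,6R,8aR)-3-hydroxy-6,8a-dimethyl-7-oxo-3-(propan-2-yl)decahydroazulen-4-yl 4-methoxybenzoate
Product: 20 (3R,3aS,4S,8aR)-3-hydroxy-6,8a-dimethyl-7-oxo-3-(propan-2-yl)-1,2,3,3a,4,7,8,8a-octahydroazulen-4-yl 4-methoxybenzoate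
Conditions: IBX (2.5 equiv), DMSO/toluene, 70 °C
Reagents that add atoms: none
Why: IBX dehydrogenation of the ketone (Nicolaou desaturation) can only introduce the C5=C6 double bond, because the other α-carbon C8 has no β-hydrogen next to the quaternary C8a.

Step 15
Reactants: 20 (3R,3aS,4S,8aR)-3-hydroxy-6,8a-dimethyl-7-oxo-3-(propan-2-yl)-1,2,3,3a,4,7,8,8a-octahydroazulen-4-yl 4-methoxybenzoate
Product: 21 (3R,3aS,4S,7R,8aR)-3,7-dihydroxy-6,8a-dimethyl-3-(propan-2-yl)-1,2,3,3a,4,7,8,8a-octahydroazulen-4-yl 4-methoxybenzoate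
Conditions: NaBH4, CeCl3·7H2O, MeOH, −78 °C
Reagents that add atoms: none
Why: Luche reduction gives clean 1,2-reduction of the enone, and hydride attack from the face opposite the axial angular methyl group, which stands 1,3 to C7, should place the new hydroxyl cis to that methyl as in the (7R) target while the anisoate is untouched.

**Compound list**

1 | (E)-but-2-enal | C/C=C/C=O | starting material
2 | ethyl 2-(triphenylphosphoranylidene)propanoate | CCOC(=O)C(C)=P(c1ccccc1)(c1ccccc1)c1ccccc1 | starting material
3 | ethyl (2E,4E)-2-methylhexa-2,4-dienoate | CCOC(=O)/C(C)=C/C=C/C | intermediate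
4 | (2E,4E)-2-methylhexa-2,4-dien-1-ol | OC/C(C)=C/C=C/C | intermediate
5 | (2E,4E)-1-bromo-2-methylhexa-2,4-diene | BrC/C(C)=C/C=C/C | intermediate
6 | pentane-2,4-dione | CC(=O)CC(C)=O | starting material
7 | (7E,9E)-7-methylundeca-7,9-diene-2,4-dione | CC(=O)CC(=O)CC/C(C)=C/C=C/C | intermediate
8 | (7E,9E)-3-diazo-7-methylundeca-7,9-diene-2,4-dione | CC(=O)C(=[N+]=[N-])C(=O)CC/C(C)=C/C=C/C | intermediate
9 | (7E,9E)-2-[(tert-butyldimethylsilyl)oxy]-3-diazo-7-methylundeca-1,7,9-trien-4-one | C=C(O[Si](C)(C)C(C)(C)C)C(=[N+]=[N-])C(=O)CC/C(C)=C/C=C/C | intermediate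
10 | (1S,5R,6R)-1-{1-[(tert-butyldimethylsilyl)oxy]ethenyl}-5-methyl-6-[(1E)-prop-1-en-1-yl]bicyclo[3.1.0]hexan-2-one, the two alkenyl groups cis | O=C1CC[C@]2(C)[C@@H](/C=C/C)[C@]12C(=C)O[Si](C)(C)C(C)(C)C | intermediate
11 | (6R,8aR)-4-[(tert-butyldimethylsilyl)oxy]-6,8a-dimethyl-2,5,6,8a-tetrahydroazulen-3(1H)-one | C[C@H]1C=C[C@@]2(C)CCC(=O)C2=C(O[Si](C)(C)C(C)(C)C)C1 | intermediate
12 | (3R,6R,8aR)-4-[(tert-butyldimethylsilyl)oxy]-6,8a-dimethyl-3-(propan-2-yl)-1,2,3,5,6,8a-hexahydroazulen-3-ol | C[C@H]1C=C[C@@]2(C)CC[C@@](O)(C(C)C)C2=C(O[Si](C)(C)C(C)(C)C)C1 | intermediate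
13 | (3R,6R,8aR)-3-hydroxy-6,8a-dimethyl-3-(propan-2-yl)-2,3,3a,5,6,8a-hexahydroazulen-4(1H)-one, both C3a epimers (centre left open) | O=C1C[C@@H](C)C=C[C@@]2(C)CC[C@@](O)(C(C)C)C12 | intermediate
14 | (3R,3aR,6R,8aR)-3-hydroxy-6,8a-dimethyl-3-(propan-2-yl)-2,3,3a,5,6,8a-hexahydroazulen-4(1H)-one, trans-fused | O=C1C[C@@H](C)C=C[C@@]2(C)CC[C@@](O)(C(C)C)[C@H]12 | intermediate
15 | (3R,3aS,4S,6R,8aR)-6,8a-dimethyl-3-(propan-2-yl)-1,2,3,3a,4,5,6,8a-octahydroazulene-3,4-diol | O[C@H]1C[C@@H](C)C=C[C@@]2(C)CC[C@@](O)(C(C)C)[C@H]12 | intermediate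
16 | 4-methoxybenzoyl chloride | COc1ccc(cc1)C(Cl)=O | starting material
17 | (3R,3aS,4S,6R,8aR)-3-hydroxy-6,8a-dimethyl-3-(propan-2-yl)-1,2,3,3a,4,5,6,8a-octahydroazulen-4-yl 4-methoxybenzoate | COc1ccc(cc1)C(=O)O[C@H]1C[C@@H](C)C=C[C@@]2(C)CC[C@@](O)(C(C)C)[C@H]12 | intermediate
18 | (3R,3aS,4S,6R,8aR)-3,7-dihydroxy-6,8a-dimethyl-3-(propan-2-yl)decahydroazulen-4-yl 4-methoxybenzoate, both C7 epimers (centre left open) | COc1ccc(cc1)C(=O)O[C@H]1C[C@@H](C)C(O)C[C@@]2(C)CC[C@@](O)(C(C)C)[C@H]12 | intermediate
19 | (3R,3aS,4S,6R,8aR)-3-hydroxy-6,8a-dimethyl-7-oxo-3-(propan-2-yl)decahydroazulen-4-yl 4-methoxybenzoate | COc1ccc(cc1)C(=O)O[C@H]1C[C@@H](C)C(=O)C[C@@]2(C)CC[C@@](O)(C(C)C)[C@H]12 | intermediate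
20 | (3R,3aS,4S,8aR)-3-hydroxy-6,8a-dimethyl-7-oxo-3-(propan-2-yl)-1,2,3,3a,4,7,8,8a-octahydroazulen-4-yl 4-methoxybenzoate | COc1ccc(cc1)C(=O)O[C@H]1C=C(C)C(=O)C[C@@]2(C)CC[C@@](O)(C(C)C)[C@H]12 | intermediate
21 | (3R,3aS,4S,7R,8aR)-3,7-dihydroxy-6,8a-dimethyl-3-(propan-2-yl)-1,2,3,3a,4,7,8,8a-octahydroazulen-4-yl 4-methoxybenzoate | COc1ccc(C(=O)O[C@H]2C=C(C)[C@H](O)C[C@@]3(C)CC[C@@](O)(C(C)C)[C@H]23)cc1 | target

**Totals**

Total step count: 15. Longest linear sequence: 15 steps (1 to 21).

**Steps most likely to fail**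

Step 7. The chiral carboxylate may discriminate poorly between the two faces of the trisubstituted alkene in the intramolecular cyclopropanation, so that the cascade works but the enantiomeric purity is too low. The fallback sets out from 9 and changes from catalyst control to resolution. Step 7 is run with achiral Rh2(OAc)4 and the racemate is carried through steps 8 to 10. The secondary C4 hydroxyl of the racemic diol is esterified with (S)-2-methoxy-2-phenylacetic acid (DCC, DMAP, CH2Cl2). The diastereomeric esters are separated by chromatography, and the (3R,3aS,4S,6R,8aR)-diol (2S)-2-methoxy-2-phenylacetate F1 is cleaved with LiOH in THF/H2O. The route is rejoined at 15.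

Step 9. Epimerisation at the hindered ring-fusion carbon may be slow, and the tertiary aldolate may instead undergo retro-aldol opening of the five-membered ring. The fallback sets out from 13 and blocks the retro-aldol path. The tertiary hydroxyl is silylated with 1-(trimethylsilyl)imidazole to give the trimethylsilyl ether of the ketol as its C3a epimers F2. This is equilibrated with DBU in toluene to the trans-fused trimethylsilyl ether F3, in which the acyl carbon is trans to the isopropyl group. The silyl group is removed with citric acid in MeOH, and the route is rejoined at 14.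

Step 6. Deprotonation at the C5 methylene may compete with deprotonation of the acetyl methyl group, giving the regioisomeric enol silane. The fallback sets out from 6 (with 5) and fixes the regiochemistry by symmetry, replacing steps 4 to 6. Diazo transfer onto 6 (4-acetamidobenzenesulfonyl azide, Et3N) gives 3-diazopentane-2,4-dione F4. TBSOTf and Et3N give the single mono enol silane 4-[(tert-butyldimethylsilyl)oxy]-3-diazopent-4-en-2-one F5. Kinetic deprotonation of the remaining acetyl group with LiN(SiMe3)2 at −78 °C and alkylation with bromide 5 in THF/DMPU rejoins the route at 9.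

**Further compounds**

F1 | step 7 | (3R,3aS,4S,6R,8aR)-3-hydroxy-6,8a-dimethyl-3-(propan-2-yl)-1,2,3,3a,4,5,6,8a-octahydroazulen-4-yl (2S)-2-methoxy-2-phenylacetate | O=C(O[C@H]1C[C@@H](C)C=C[C@@]2(C)CC[C@@](O)(C(C)C)[C@H]12)[C@@H](OC)c1ccccc1
F2 | step 9 | (3R,6R,8aR)-6,8a-dimethyl-3-(propan-2-yl)-3-[(trimethylsilyl)oxy]-2,3,3a,5,6,8a-hexahydroazulen-4(1H)-one, both C3a epimers | O=C1C[C@@H](C)C=C[C@@]2(C)CC[C@@](O[Si](C)(C)C)(C(C)C)C12
F3 | step 9 | (3R,3aR,6R,8aR)-6,8a-dimethyl-3-(propan-2-yl)-3-[(trimethylsilyl)oxy]-2,3,3a,5,6,8a-hexahydroazulen-4(1H)-one | O=C1C[C@@H](C)C=C[C@@]2(C)CC[C@@](O[Si](C)(C)C)(C(C)C)[C@H]12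
F4 | step 6 | 3-diazopentane-2,4-dione | CC(=O)C(=[N+]=[N-])C(C)=O
F5 | step 6 | 4-[(tert-butyldimethylsilyl)oxy]-3-diazopent-4-en-2-one | C=C(O[Si](C)(C)C(C)(C)C)C(=[N+]=[N-])C(C)=O
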